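**Retrosynthetic overview**
- The two 4-hydroxybenzoate esters are cut last (double esterification of a C3-hydroxymethyl/allylic diol), and the (E)-hydroxypropenyl arm is cut at the C5 aryl–alkenyl bond (Suzuki coupling on a C5 bromide).
- The route rests on one feature: C2 carries a single aryl group and lies between O1 and C3, so the dihydrofuran ring divides into the four-atom unit O1–C7a–C3a–C3 (an ortho-quinone methide) and a one-carbon aryl–CH unit (a benzylic sulfonium ylide).
- A [4+1] annulation joins them, forming C2–C3 first and O1–C2 second, with the C2-symmetric thiolane on sulfur controlling C2 and the trans relationship fixing C3.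
- The quinone methide comes from a 2-(1-tosylalkyl)phenol made from 5-bromo-2-hydroxy-3-methoxybenzaldehyde; the ylide comes from a sulfonium triflate made from syringaldehyde and (2S,5S)-2,5-dimethylthiolane.
- Ring order: all benzene rings are bought; the dihydrofuran ring is the only ring made (step 11).

Key step: step 11

Assumption: the sense of induction of the thiolane is taken from its behaviour in benzylidene transfer to aldehydes (the methyl group cis to the ylide carbon shields one ylide face), which assigns the 2S series to the (2S,5S)-sulfide; both enantiomers of hexane-2,5-diol and the alkenylboronate of step 13 are taken as purchasable.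

**Route**

Step 1
Reactants: 1 5-bromo-2-hydroxy-3-methoxybenzaldehyde
Product: 2 4-bromo-2-methoxy-6-vinylphenol
Conditions: Ph3PCH3Br (2.5 equiv), KOtBu (2.5 equiv), THF, 0 °C → rt
Reagents that add atoms: methyltriphenylphosphonium bromide, C[P+](c1ccccc1)(c1ccccc1)c1ccccc1.[Br-]
Why: Wittig methylenation of a salicylaldehyde should proceed on the phenoxide when the ylide is in excess, the first equivalent of base being taken up by the phenol.

Step 2
Reactants: 2 4-bromo-2-methoxy-6-vinylphenol
Product: 3 rac-1-(5-bromo-2-hydroxy-3-methoxyphenyl)ethane-1,2-diol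
Conditions: K2OsO4·2H2O (1 mol%), NMO (1.3 equiv), acetone/H2O (5:1), rt
Reagents that add atoms: N-methylmorpholine N-oxide, C[N+]1([O-])CCOCC1; water, O
Why: Osmium-catalysed syn-dihydroxylation of the terminal styrene with NMO as reoxidant should give the diol, and the new benzylic centre is left racemic because step 11 destroys it.

Step 3
Reactants: 3 rac-1-(5-bromo-2-hydroxy-3-methoxyphenyl)ethane-1,2-diol
Product: 4 rac-4-bromo-2-[2-(tert-butyldimethylsilyloxy)-1-hydroxyethyl]-6-methoxyphenol
Conditions: TBSCl (1.05 equiv), imidazole (2.2 equiv), DMF/CH2Cl2, −20 → 0 °C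
Reagents that add atoms: tert-butyldimethylsilyl chloride, CC(C)(C)[Si](C)(C)Cl
Why: Silyl ether formation should be fastest at the unhindered primary hydroxyl, since the secondary benzylic hydroxyl and the hydrogen-bonded 2,6-disubstituted phenol react more slowly with one equivalent of the bulky chlorosilane at low temperature.

Step 4
Reactants: 4 rac-4-bromo-2-[2-(tert-butyldimethylsilyloxy)-1-hydroxyethyl]-6-methoxyphenol
Product: 5 rac-4-bromo-2-methoxy-6-[2-(tert-butyldimethylsilyloxy)-1-tosylethyl]phenol
Conditions: p-TolSO2H (1.5 equiv), MgSO4, CH2Cl2, 0 °C → rt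
Reagents that add atoms: p-toluenesulfinic acid, Cc1ccc(S(=O)O)cc1
Why: Acid-promoted SN1-type substitution, in which the ortho-hydroxyl assists loss of the benzylic hydroxyl as water and the sulfinate is captured at sulfur, is the standard entry to 2-(1-tosylalkyl)phenols, and the weak acid in a dried aprotic medium should spare the primary TBS ether.

Step 5
Reactants: 6 syringaldehyde (4-hydroxy-3,5-dimethoxybenzaldehyde)
Product: 7 3,5-dimethoxy-4-(triisopropylsilyloxy)benzaldehyde
Conditions: TIPSCl (1.3 equiv), imidazole (2.5 equiv), DMAP (0.1 equiv), DMF, rt → 40 °C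
Reagents that add atoms: triisopropylsilyl chloride, CC(C)[Si](Cl)(C(C)C)C(C)C
Why: Silylation of the acidic para-formyl phenol should give a hindered aryl TIPS ether, flanked by two methoxy groups, that withstands the carbonate, phosphate and mild acid used later.

Step 6
Reactants: 7 3,5-dimethoxy-4-(triisopropylsilyloxy)benzaldehyde
Product: 8 [3,5-dimethoxy-4-(triisopropylsilyloxy)phenyl]methanol
Conditions: NaBH4 (1.0 equiv), MeOH/THF, 0 °C
Reagents that add atoms: none
Why: Borohydride reduction of the aryl aldehyde to the benzylic alcohol leaves the aryl silyl ether untouched.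

Step 7
Reactants: 8 [3,5-dimethoxy-4-(triisopropylsilyloxy)phenyl]methanol
Product: 9 3,5-dimethoxy-4-(triisopropylsilyloxy)benzyl bromide
Conditions: PBr3 (0.4 equiv), CH2Cl2, 0 °C; used at once
Reagents that add atoms: phosphorus tribromide, BrP(Br)Br
Why: Bromination of a primary benzylic alcohol with PBr3 (phosphite ester, then displacement by bromide) is fast for this electron-rich system, whose labile bromide is carried on without storage.

Step 8
Reactants: 10 (2R,5R)-hexane-2,5-diol
Product: 11 (2R,5R)-hexane-2,5-diyl dimethanesulfonate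
Conditions: MsCl (2.4 equiv), Et3N (3 equiv), CH2Cl2, −20 → 0 °C
Reagents that add atoms: methanesulfonyl chloride, CS(=O)(=O)Cl
Why: Mesylation takes place at oxygen, so both secondary stereocentres are retained.

Step 9
Reactants: 11 (2R,5R)-hexane-2,5-diyl dimethanesulfonate
Product: 12 (2S,5S)-2,5-dimethylthiolane
Conditions: Na2S·9H2O (1.2 equiv), DMSO, rt
Reagents that add atoms: sodium sulfide, [Na+].[Na+].[S-2]
Why: Double SN2 displacement by sulfide (intermolecular, then 5-exo-tet) inverts both centres and should give the C2-symmetric trans-thiolane as the (2S,5S) enantiomer.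

Step 10
Reactants: 9 3,5-dimethoxy-4-(triisopropylsilyloxy)benzyl bromide; 12 (2S,5S)-2,5-dimethylthiolane (1.3 equiv)
Product: 13 (2S,5S)-1-[3,5-dimethoxy-4-(triisopropylsilyloxy)benzyl]-2,5-dimethylthiolanium trifluoromethanesulfonate
Conditions: AgOSO2CF3 (1.05 equiv), CH2Cl2, −30 °C → rt, dark
Reagents that add atoms: silver trifluoromethanesulfonate, [Ag+].[O-]S(=O)(=O)C(F)(F)F
Why: S-Alkylation of the hindered sulfide is driven to completion by halide abstraction, the non-nucleophilic triflate prevents dealkylation of the salt, and because sulfur in the C2-symmetric thiolane is not a stereocentre a single salt should form.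

Step 11
Reactants: 5 rac-4-bromo-2-methoxy-6-[2-(tert-butyldimethylsilyloxy)-1-tosylethyl]phenol (1.3 equiv, added slowly); 13 (2S,5S)-1-[3,5-dimethoxy-4-(triisopropylsilyloxy)benzyl]-2,5-dimethylthiolanium trifluoromethanesulfonate
Product: 17 (2S,3R)-5-bromo-3-(tert-butyldimethylsilyloxymethyl)-7-methoxy-2-[3,5-dimethoxy-4-(triisopropylsilyloxy)phenyl]-2,3-dihydrobenzofuran, via ortho-quinone methide 14 (not isolated), via benzylic sulfonium ylide 15 (not isolated), via phenoxide–sulfonium betaine 16 (not isolated)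
Conditions: Cs2CO3 (3 equiv), CH2Cl2, −20 °C → rt
Reagents that add atoms: none
Why: Cs2CO3 deprotonates the phenol of 5, which expels p-toluenesulfinate to give quinone methide 14 (its exocyclic carbon is the future C3), and deprotonates 13 to the semi-stabilised ylide 15 (its carbon is the future C2); conjugate addition of 15 to 14 forms C2–C3 with rearomatisation to betaine 16, whose phenoxide then displaces the thiolane at C2 with inversion to form O1–C2. The closest known reaction type is the formal [4+1] annulation of ortho-quinone methides released from 2-(1-tosylalkyl)phenols with sulfonium ylides, which gives trans-2,3-dihydrobenzofurans and has chiral-sulfide variants. The dihydrofuran ring closes by 5-exo-tet substitution. C2 is controlled by the thiolane: the ylide aryl group points away from the ring and the methyl group cis to the ylide carbon shields one face, and this model, after the change of CIP priorities at C2, assigns 2S to the (2S,5S)-sulfide. C3 is set relative to C2 in the addition step by the open approach that keeps the syringyl and CH2OTBS groups apart, which should give the trans ring. The step needs ylide capture to outrun tautomerisation of 14 to a vinylogous silyl enol ether, and slow addition of 5 to an excess of the nucleophilic ylide at low temperature, together with the electron-poor bromo-substituted quinone methide, should secure this.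

Step 12
Reactants: 17 (2S,3R)-5-bromo-3-(tert-butyldimethylsilyloxymethyl)-7-methoxy-2-[3,5-dimethoxy-4-(triisopropylsilyloxy)phenyl]-2,3-dihydrobenzofuran
Product: 18 [(2S,3R)-5-bromo-2-[3,5-dimethoxy-4-(triisopropylsilyloxy)phenyl]-7-methoxy-2,3-dihydrobenzofuran-3-yl]methanol
Conditions: CSA (0.1 equiv), MeOH/CH2Cl2 (1:1), 0 °C → rt
Reagents that add atoms: none
Why: Acid-catalysed methanolysis cleaves the primary alkyl TBS ether far faster than the hindered aryl TIPS ether, and it is run before the acid-sensitive cinnamyl alcohol is present.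

Step 13
Reactants: 18 [(2S,3R)-5-bromo-2-[3,5-dimethoxy-4-(triisopropylsilyloxy)phenyl]-7-methoxy-2,3-dihydrobenzofuran-3-yl]methanol; 19 (E)-3-(4,4,5,5-tetramethyl-1,3,2-dioxaborolan-2-yl)prop-2-en-1-ol (1.5 equiv)
Product: 20 (E)-3-[(2S,3R)-2-[3,5-dimethoxy-4-(triisopropylsilyloxy)phenyl]-3-(hydroxymethyl)-7-methoxy-2,3-dihydrobenzofuran-5-yl]prop-2-en-1-ol
Conditions: Pd(OAc)2 (5 mol%), SPhos (10 mol%), K3PO4 (3 equiv), THF/H2O (10:1), 60 °C
Reagents that add atoms: none
Why: Suzuki–Miyaura coupling of the electron-rich aryl bromide with the (E)-alkenylboronate should proceed with retention of alkene geometry, the electron-rich biarylphosphine easing oxidative addition and the phosphate base sparing the aryl silyl ether.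

Step 14
Reactants: 21 4-hydroxybenzoic acid
Product: 23 4-(tert-butyldimethylsilyloxy)benzoic acid, via silyl ester 22 (not isolated)
Conditions: TBSCl (2.3 equiv), imidazole (5 equiv), DMF, rt; then AcOH/THF/H2O (3:1:1), rt
Reagents that add atoms: tert-butyldimethylsilyl chloride, CC(C)(C)[Si](C)(C)Cl
Why: Exhaustive silylation followed by selective hydrolysis of the silyl ester, which cleaves far faster than the aryl silyl ether, should give the O-protected acid.

Step 15
Reactants: 20 (E)-3-[(2S,3R)-2-[3,5-dimethoxy-4-(triisopropylsilyloxy)phenyl]-3-(hydroxymethyl)-7-methoxy-2,3-dihydrobenzofuran-5-yl]prop-2-en-1-ol; 23 4-(tert-butyldimethylsilyloxy)benzoic acid (2.4 equiv)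
Product: 24 (E)-3-[(2S,3R)-3-{[4-(tert-butyldimethylsilyloxy)benzoyloxy]methyl}-2-[3,5-dimethoxy-4-(triisopropylsilyloxy)phenyl]-7-methoxy-2,3-dihydrobenzofuran-5-yl]prop-2-enyl 4-(tert-butyldimethylsilyloxy)benzoate
Conditions: DCC (2.6 equiv), DMAP (0.3 equiv), CH2Cl2, 0 °C → rt
Reagents that add atoms: none
Why: Steglich esterification should acylate both primary hydroxyls through the acylpyridinium species under neutral conditions that leave the stereocentres, the alkene and the three aryl silyl ethers intact.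

Step 16
Reactants: 24 (E)-3-[(2S,3R)-3-{[4-(tert-butyldimethylsilyloxy)benzoyloxy]methyl}-2-[3,5-dimethoxy-4-(triisopropylsilyloxy)phenyl]-7-methoxy-2,3-dihydrobenzofuran-5-yl]prop-2-enyl 4-(tert-butyldimethylsilyloxy)benzoate
Product: 25 quiquesetinerviusin B
Conditions: Bu4NF (3.6 equiv), AcOH (3.6 equiv), THF, 0 °C → rt
Reagents that add atoms: none
Why: Fluoride-mediated desilylation removes the three aryl silyl ethers, and buffering with acetic acid keeps the phenols protonated so that the two benzoate esters should be neither cleaved nor migrated.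

**Compound list**
1 | 5-bromo-2-hydroxy-3-methoxybenzaldehyde | COc1cc(Br)cc(C=O)c1O | starting material
2 | 4-bromo-2-methoxy-6-vinylphenol | C=Cc1cc(Br)cc(OC)c1O | intermediate
3 | rac-1-(5-bromo-2-hydroxy-3-methoxyphenyl)ethane-1,2-diol | OCC(O)c1cc(Br)cc(OC)c1O | intermediate
4 | rac-4-bromo-2-[2-(tert-butyldimethylsilyloxy)-1-hydroxyethyl]-6-methoxyphenol | COc1cc(Br)cc(C(O)CO[Si](C)(C)C(C)(C)C)c1O | intermediate
5 | rac-4-bromo-2-methoxy-6-[2-(tert-butyldimethylsilyloxy)-1-tosylethyl]phenol | COc1cc(Br)cc(C(CO[Si](C)(C)C(C)(C)C)S(=O)(=O)c2ccc(C)cc2)c1O | intermediate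
6 | syringaldehyde | COc1cc(C=O)cc(OC)c1O | starting material
7 | 3,5-dimethoxy-4-(triisopropylsilyloxy)benzaldehyde | COc1cc(C=O)cc(OC)c1O[Si](C(C)C)(C(C)C)C(C)C | intermediate
8 | [3,5-dimethoxy-4-(triisopropylsilyloxy)phenyl]methanol | COc1cc(CO)cc(OC)c1O[Si](C(C)C)(C(C)C)C(C)C | intermediate
9 | 3,5-dimethoxy-4-(triisopropylsilyloxy)benzyl bromide | COc1cc(CBr)cc(OC)c1O[Si](C(C)C)(C(C)C)C(C)C | intermediate
10 | (2R,5R)-hexane-2,5-diol | C[C@@H](O)CC[C@@H](C)O | starting material
11 | (2R,5R)-hexane-2,5-diyl dimethanesulfonate | C[C@@H](OS(C)(=O)=O)CC[C@@H](C)OS(C)(=O)=O | intermediate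
12 | (2S,5S)-2,5-dimethylthiolane | C[C@H]1CC[C@H](C)S1 | intermediate
13 | (2S,5S)-1-[3,5-dimethoxy-4-(triisopropylsilyloxy)benzyl]-2,5-dimethylthiolanium trifluoromethanesulfonate | C[C@H]1CC[C@H](C)[S+]1Cc1cc(OC)c(O[Si](C(C)C)(C(C)C)C(C)C)c(OC)c1.[O-]S(=O)(=O)C(F)(F)F | intermediate
14 | 4-bromo-6-[2-(tert-butyldimethylsilyloxy)ethylidene]-2-methoxycyclohexa-2,4-dien-1-one (ortho-quinone methide, alkene geometry not fixed) | COC1=CC(Br)=CC(=CCO[Si](C)(C)C(C)(C)C)C1=O | intermediate
15 | ylide of 13: (2S,5S)-2,5-dimethylthiolanium [3,5-dimethoxy-4-(triisopropylsilyloxy)phenyl]methanide | C[C@H]1CC[C@H](C)[S+]1[CH-]c1cc(OC)c(O[Si](C(C)C)(C(C)C)C(C)C)c(OC)c1 | intermediate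
16 | phenoxide–sulfonium betaine (C–C adduct of 14 and 15) | COc1cc(Br)cc([C@H](CO[Si](C)(C)C(C)(C)C)[C@H](c2cc(OC)c(O[Si](C(C)C)(C(C)C)C(C)C)c(OC)c2)[S+]2[C@@H](C)CC[C@@H]2C)c1[O-] | intermediate
17 | (2S,3R)-5-bromo-3-(tert-butyldimethylsilyloxymethyl)-7-methoxy-2-[3,5-dimethoxy-4-(triisopropylsilyloxy)phenyl]-2,3-dihydrobenzofuran | COc1cc([C@H]2Oc3c(OC)cc(Br)cc3[C@@H]2CO[Si](C)(C)C(C)(C)C)cc(OC)c1O[Si](C(C)C)(C(C)C)C(C)C | intermediate
18 | [(2S,3R)-5-bromo-2-[3,5-dimethoxy-4-(triisopropylsilyloxy)phenyl]-7-methoxy-2,3-dihydrobenzofuran-3-yl]methanol | COc1cc([C@H]2Oc3c(OC)cc(Br)cc3[C@@H]2CO)cc(OC)c1O[Si](C(C)C)(C(C)C)C(C)C | intermediate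
19 | (E)-3-(4,4,5,5-tetramethyl-1,3,2-dioxaborolan-2-yl)prop-2-en-1-ol | OC/C=C/B1OC(C)(C)C(C)(C)O1 | starting material
20 | (E)-3-[(2S,3R)-2-[3,5-dimethoxy-4-(triisopropylsilyloxy)phenyl]-3-(hydroxymethyl)-7-methoxy-2,3-dihydrobenzofuran-5-yl]prop-2-en-1-ol | COc1cc([C@H]2Oc3c(OC)cc(/C=C/CO)cc3[C@@H]2CO)cc(OC)c1O[Si](C(C)C)(C(C)C)C(C)C | intermediate
21 | 4-hydroxybenzoic acid | O=C(O)c1ccc(O)cc1 | starting material
22 | tert-butyldimethylsilyl 4-(tert-butyldimethylsilyloxy)benzoate | CC(C)(C)[Si](C)(C)OC(=O)c1ccc(O[Si](C)(C)C(C)(C)C)cc1 | intermediate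
23 | 4-(tert-butyldimethylsilyloxy)benzoic acid | OC(=O)c1ccc(O[Si](C)(C)C(C)(C)C)cc1 | intermediate
24 | bis[4-(tert-butyldimethylsilyloxy)benzoate] of 20 | COc1cc([C@H]2Oc3c(OC)cc(/C=C/COC(=O)c4ccc(O[Si](C)(C)C(C)(C)C)cc4)cc3[C@@H]2COC(=O)c2ccc(O[Si](C)(C)C(C)(C)C)cc2)cc(OC)c1O[Si](C(C)C)(C(C)C)C(C)C | intermediate
25 | quiquesetinerviusin B | COc1cc([C@H]2Oc3c(OC)cc(/C=C/COC(=O)c4ccc(O)cc4)cc3[C@@H]2COC(=O)c2ccc(O)cc2)cc(OC)c1O | target

**Step count**
Total: 16 steps. Longest linear sequence: 9 steps (1 → 25 through steps 1–4, 11–13, 15 and 16; the same length from 6 through steps 5–7, 10, 11–13, 15 and 16).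

**Steps most likely to fail**

Step 11. The quinone methide may tautomerise by hydrogen shift to a vinylogous silyl enol ether before the ylide captures it, or the ylide may add with poor face selectivity. The fallback sets out from 2 and 9 and comes back at 18; it forms the two ring bonds in the reverse order by a rhodium-carbenoid C–H insertion.
- Phenol 2 is O-alkylated with bromide 9 (K2CO3, DMF) to 5-bromo-2-{[3,5-dimethoxy-4-(triisopropylsilyloxy)benzyl]oxy}-1-methoxy-3-vinylbenzene F1.
- Hydroboration with 9-BBN and oxidation with NaBO3 should give 2-(5-bromo-2-{[3,5-dimethoxy-4-(triisopropylsilyloxy)benzyl]oxy}-3-methoxyphenyl)ethanol F2.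
- Oxidation with TEMPO/PhI(OAc)2 in MeCN/H2O gives the corresponding arylacetic acid F3, and Me3SiCHN2 converts it to its methyl ester F4.
- Diazo transfer (4-acetamidobenzenesulfonyl azide, DBU, MeCN) gives the methyl aryldiazoacetate F5.
- Rh2(R-PTTL)4 (PTTL = N-phthaloyl-tert-leucinate; the mirror-image catalyst if the 2R series forms) in toluene at −60 °C should insert the carbenoid into one of the two enantiotopic benzylic C–H bonds next to the ether oxygen. This closes the ring to the cis ester methyl (2S,3R)-5-bromo-2-[3,5-dimethoxy-4-(triisopropylsilyloxy)phenyl]-7-methoxy-2,3-dihydrobenzofuran-3-carboxylate F6.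
- DBU in toluene epimerises C3 to the trans ester methyl (2S,3S)-5-bromo-2-[3,5-dimethoxy-4-(triisopropylsilyloxy)phenyl]-7-methoxy-2,3-dihydrobenzofuran-3-carboxylate F7, and LiBH4 in THF reduces it to 18.

Step 4. The primary TBS ether may be lost under the acid, or the benzylic cation may undergo a pinacol-type hydride shift to an arylacetaldehyde instead of capturing sulfinate. The fallback sets out from 3 and comes back at 5; it reverses the order of substitution and protection. Triol 3, which has no acid-labile group, is treated with p-TolSO2Na in aqueous HCO2H to give rac-4-bromo-2-(2-hydroxy-1-tosylethyl)-6-methoxyphenol F8. Its primary hydroxyl is then silylated with TBSOTf/2,6-lutidine in CH2Cl2 at −78 °C, a hindered non-nucleophilic base at a temperature that should not trigger sulfinate loss, to give 5.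

Step 10. The electron-rich benzyl bromide may ionise and self-alkylate (Friedel–Crafts) or decompose before the hindered sulfide captures it. The fallback sets out from 8 and 12 and comes back at 13; it is a direct dehydrative S-alkylation that avoids both the bromide and the silver salt (no new compound, F0). Alcohol 8 and sulfide 12 are treated with CF3SO3H (1 equiv) in CH2Cl2 at −40 °C, so that the benzylic cation from the protonated alcohol is formed in the presence of excess sulfide and trapped as triflate 13.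

**Further compounds**
F1 | step 11 | 5-bromo-2-{[3,5-dimethoxy-4-(triisopropylsilyloxy)benzyl]oxy}-1-methoxy-3-vinylbenzene | C=Cc1cc(Br)cc(OC)c1OCc1cc(OC)c(O[Si](C(C)C)(C(C)C)C(C)C)c(OC)c1
F2 | step 11 | 2-(5-bromo-2-{[3,5-dimethoxy-4-(triisopropylsilyloxy)benzyl]oxy}-3-methoxyphenyl)ethanol | OCCc1cc(Br)cc(OC)c1OCc1cc(OC)c(O[Si](C(C)C)(C(C)C)C(C)C)c(OC)c1
F3 | step 11 | (5-bromo-2-{[3,5-dimethoxy-4-(triisopropylsilyloxy)benzyl]oxy}-3-methoxyphenyl)acetic acid | OC(=O)Cc1cc(Br)cc(OC)c1OCc1cc(OC)c(O[Si](C(C)C)(C(C)C)C(C)C)c(OC)c1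
F4 | step 11 | methyl (5-bromo-2-{[3,5-dimethoxy-4-(triisopropylsilyloxy)benzyl]oxy}-3-methoxyphenyl)acetate | COC(=O)Cc1cc(Br)cc(OC)c1OCc1cc(OC)c(O[Si](C(C)C)(C(C)C)C(C)C)c(OC)c1
F5 | step 11 | methyl 2-diazo-2-(5-bromo-2-{[3,5-dimethoxy-4-(triisopropylsilyloxy)benzyl]oxy}-3-methoxyphenyl)acetate | COC(=O)C(=[N+]=[N-])c1cc(Br)cc(OC)c1OCc1cc(OC)c(O[Si](C(C)C)(C(C)C)C(C)C)c(OC)c1
F6 | step 11 | methyl (2S,3R)-5-bromo-2-[3,5-dimethoxy-4-(triisopropylsilyloxy)phenyl]-7-methoxy-2,3-dihydrobenzofuran-3-carboxylate (cis) | COc1cc([C@H]2Oc3c(OC)cc(Br)cc3[C@H]2C(=O)OC)cc(OC)c1O[Si](C(C)C)(C(C)C)C(C)C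
F7 | step 11 | methyl (2S,3S)-5-bromo-2-[3,5-dimethoxy-4-(triisopropylsilyloxy)phenyl]-7-methoxy-2,3-dihydrobenzofuran-3-carboxylate (trans) | COc1cc([C@H]2Oc3c(OC)cc(Br)cc3[C@@H]2C(=O)OC)cc(OC)c1O[Si](C(C)C)(C(C)C)C(C)C
F8 | step 4 | rac-4-bromo-2-(2-hydroxy-1-tosylethyl)-6-methoxyphenol | COc1cc(Br)cc(C(CO)S(=O)(=O)c2ccc(C)cc2)c1O
F0 | step 10 | none | none
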